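Atom labels C1–C15 are germacrane numbers of the target. The ten-membered carbocycle is cut at C2–C3. That bond is made by a palladium-catalysed decarboxylative allylation that contracts a twelve-membered allyl β-keto lactone to the ten-membered ketone: one operation expels CO2, forms C2–C3 and closes the carbocycle. It exploits two features: the C1 ketone can enolize only toward C2 because C10 is fully substituted, and C3 is the allylic terminus of the Z C4=C5 alkene that later becomes the epoxide. The lactone carries the ester carbonyl between C2 and O–C3, a C6-epimeric silyl ether, and C7, C8, C10 and C11 already set.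

Key step: step 23

Assumption: (R,R)-ProPhenol is taken to deliver the alkyne in step 6 to the aldehyde face that gives the 6S alcohol; the antipodal ligand is equally available if the sense is opposite.

Step 1
Reactants: 1 (S)-2-methylglycidol
Product: 2 (R)-2-methylpent-4-yne-1,2-diol
Conditions: LiC≡CH·H2NCH2CH2NH2, DMSO, 0 to 25 °C; then H2O
Reagents that add atoms: lithium acetylide ethylenediamine complex, [Li]C#C.NCCN
Why: Acetylide opens the 2,2-disubstituted epoxide by SN2 attack at the unsubstituted CH2 (epoxide alkynylation), so the quaternary carbinol centre C10 is carried over unchanged.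

Step 2
Reactants: 2 (R)-2-methylpent-4-yne-1,2-diol
Product: 3 (R)-2,2,4-trimethyl-4-(prop-2-yn-1-yl)-1,3-dioxolane
Conditions: 2,2-dimethoxypropane, PPTS (cat.), CH2Cl2, 25 °C
Reagents that add atoms: 2,2-dimethoxypropane, COC(C)(C)OC
Why: Acid-catalysed transketalization closes the five-membered acetonide over the primary and tertiary hydroxyls (acetonide protection) and leaves the alkyne free.

Step 3
Reactants: 4 propargyl alcohol
Product: 5 (Z)-3-iodo-2-methylprop-2-en-1-ol
Conditions: MeMgBr, CuI (10 mol%), THF, −10 to 25 °C; then I2, −10 °C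
Reagents that add atoms: methylmagnesium bromide, C[Mg]Br; iodine, II
Why: CuI-catalysed anti carbomagnesiation of the propargylic alkoxide (Duboudin reaction) places methyl on C4 and magnesium on C5 cis to the CH2O group through a five-membered chelate, and iodinolysis with retention fixes the Z C4=C5 geometry.

Step 4
Reactants: 5 (Z)-3-iodo-2-methylprop-2-en-1-ol
Product: 6 (Z)-3-iodo-2-methylallyl 4-methoxybenzyl ether
Conditions: NaH, 4-methoxybenzyl chloride, Bu4NI (cat.), THF, 0 to 25 °C
Reagents that add atoms: 4-methoxybenzyl chloride, COc1ccc(CCl)cc1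
Why: Williamson etherification of the primary allylic alkoxide with the benzylic chloride; the vinyl iodide does not react with NaH.

Step 5
Reactants: 6 (Z)-3-iodo-2-methylallyl 4-methoxybenzyl ether
Product: 7 (Z)-4-(4-methoxybenzyloxy)-3-methylbut-2-enal
Conditions: t-BuLi (2.1 equiv), Et2O, −78 °C; DMF; aq. NH4Cl
Reagents that add atoms: N,N-dimethylformamide, CN(C)C=O
Why: Iodine–lithium exchange proceeds with retention of alkene geometry and the alkenyllithium is formylated by DMF (Bouveault formylation), giving the Z enal, which is used at once to avoid Z to E isomerization.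

Step 6
Reactants: 3 (R)-2,2,4-trimethyl-4-(prop-2-yn-1-yl)-1,3-dioxolane, 7 (Z)-4-(4-methoxybenzyloxy)-3-methylbut-2-enal
Product: 8 (6S)-enynol with C3 PMB ether, Z C4=C5, C7≡C8 alkyne, C1/C10 acetonide
Conditions: Me2Zn, (R,R)-ProPhenol (20 mol%), Ph3PO (40 mol%), toluene, 0 °C
Reagents that add atoms: none
Why: The zinc alkynylide of 3 adds to the aldehyde within the chiral dinuclear zinc–ProPhenol pocket (Trost asymmetric alkynylation), so C6 is set by catalyst-controlled facial selection and any C6 epimer is a separable diastereomer because C10 is fixed.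

Step 7
Reactants: 8 (6S)-enynol
Product: 9 dienol with E C7=C8 alkene
Conditions: NaAlH2(OCH2CH2OCH3)2, THF, 0 to 25 °C; Rochelle salt work-up
Reagents that add atoms: none
Why: Alkoxide-directed trans hydroalumination of the propargylic alcohol and protonolysis (Red-Al reduction) gives only the E C7=C8 alkene, while the isolated Z alkene and the ethers are inert.

Step 8
Reactants: 9 dienol
Product: 10 anti epoxy alcohol with trans C7–C8 epoxide
Conditions: Ti(OiPr)4 (20 mol%), L-(+)-diisopropyl tartrate (24 mol%), t-BuOOH, 4 Å molecular sieves, CH2Cl2, −20 °C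
Reagents that add atoms: tert-butyl hydroperoxide, CC(C)(C)OO
Why: Sharpless asymmetric epoxidation with the matched L-tartrate epoxidizes the E alkene on the face anti to the C6 hydroxyl (erythro product), setting C7 and C8 by reagent and substrate control together, while the cis-substituted Z alkene is both mismatched and intrinsically slow.

Step 9
Reactants: 10 anti epoxy alcohol, 11 Meldrum's acid
Product: 12 C6 malonic half ester of the epoxy alcohol
Conditions: toluene, 90 °C
Reagents that add atoms: none
Why: Thermal alcoholysis of Meldrum's acid acylates the C6 hydroxyl to the malonic half ester without base or coupling agent, so the epoxide stays intact.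

Step 10
Reactants: 12 C6 malonic half ester
Product: 13 all-trans γ-lactone acid with free C8 hydroxyl
Conditions: LiN(SiMe3)2 (2.2 equiv), THF, −78 to 25 °C; then 1 M HCl to pH 3, 0 °C
Reagents that add atoms: none
Why: The malonate dianion opens the epoxide intramolecularly at C7 in a 5-exo mode with inversion (epoxide alkylation by a tethered stabilized carbanion, as in Stork epoxide cyclizations), which forms C7–C11 and the γ-lactone and frees O8; C11 is set under thermodynamic control because its acidic α-hydrogen lets the carboxyl settle trans to the C7 side chain.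

Step 11
Reactants: 13 γ-lactone acid
Product: 15 lactone acid C8 TBS ether, via silyl ester 14 (not isolated)
Conditions: TBSOTf, 2,6-lutidine, CH2Cl2, −78 to 0 °C; then aq. citric acid/THF
Reagents that add atoms: tert-butyldimethylsilyl trifluoromethanesulfonate, CC(C)(C)[Si](C)(C)OS(=O)(=O)C(F)(F)F
Why: The silyl triflate silylates the hindered C8 hydroxyl and the acid, and the labile silyl ester is hydrolysed on work-up (silyl ether protection).

Step 12
Reactants: 15 lactone acid C8 TBS ether
Product: 17 C12 primary alcohol, via mixed anhydride 16 (not isolated)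
Conditions: i-BuOCOCl, N-methylmorpholine, THF, −15 °C; then NaBH4, H2O, 0 °C
Reagents that add atoms: none
Why: Activation as the mixed carbonic anhydride and NaBH4 reduction converts only the carboxylic acid into the C12 primary alcohol (mixed anhydride reduction), leaving lactone, alkene and silyl ether, and the trans C11 configuration is frozen once the β-dicarbonyl is gone.

Step 13
Reactants: 17 C12 primary alcohol
Product: 18 C12 benzyl ether
Conditions: 2-benzyloxy-1-methylpyridinium triflate, MgO, PhCF3, 85 °C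
Reagents that add atoms: 2-benzyloxy-1-methylpyridinium trifluoromethanesulfonate, C[n+]1ccccc1OCc1ccccc1.[O-]S(=O)(=O)C(F)(F)F
Why: Benzyl transfer from the neutral pyridinium salt (Dudley benzylation) etherifies the primary alcohol without strong base or acid, so the hydroxymethyl lactone neither epimerizes nor eliminates.

Step 14
Reactants: 18 C12 benzyl ether
Product: 19 C1,C10 diol
Conditions: AcOH/H2O (4:1), 40 °C
Reagents that add atoms: none
Why: Aqueous acetic acid hydrolyses the terminal acetonide (acetal hydrolysis), which the secondary TBS ether, the benzyl and PMB ethers and the lactone tolerate.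

Step 15
Reactants: 19 C1,C10 diol
Product: 21 C10-hydroxy C1 carboxylic acid, via hydroxy aldehyde 20 (not isolated)
Conditions: TEMPO (cat.), NaOCl (cat.), NaClO2, MeCN/phosphate buffer pH 6.7, 35 °C
Reagents that add atoms: sodium chlorite, [Na+].[O-]Cl=O
Why: TEMPO/NaOCl/NaClO2 oxidation (Zhao modification of the Anelli oxidation) takes only the primary C1 alcohol through the aldehyde to the acid, since the tertiary C10 hydroxyl cannot be oxidized and the medium is near neutral.

Step 16
Reactants: 21 C10-hydroxy C1 carboxylic acid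
Product: 22 open-chain C6,C13,C10 triol acid
Conditions: LiBH4, THF, 0 to 25 °C; then 1 M HCl to pH 3
Reagents that add atoms: none
Why: LiBH4 reduces the lactone to the C6 and C13 alcohols while the lithium carboxylate at C1 is inert (chemoselective ester reduction), so O6 and O13 are released with C6, C7 and C11 untouched.

Step 17
Reactants: 22 triol acid
Product: 23 C13 monoacetate
Conditions: vinyl acetate, immobilized Candida antarctica lipase B, t-BuOMe, 30 °C
Reagents that add atoms: vinyl acetate, CC(=O)OC=C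
Why: Lipase-catalysed transesterification with vinyl acetate (enzymatic regioselective acylation) acetylates only the unhindered primary C13 hydroxyl and not the secondary C6 or tertiary C10 hydroxyls or the acid.

Step 18
Reactants: 23 C13 monoacetate
Product: 25 C6 triethylsilyl ether acid, via silyl ester 24 (not isolated)
Conditions: Et3SiCl, imidazole, DMF, 0 °C; then H2O/THF, pH 5
Reagents that add atoms: chlorotriethylsilane, CC[Si](Cl)(CC)CC
Why: Silyl chloride with imidazole silylates the secondary allylic C6 hydroxyl but not the tertiary C10 hydroxyl (silyl ether protection), and the silyl ester formed at C1 is cleaved by water.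

Step 19
Reactants: 25 C6 triethylsilyl ether acid
Product: 27 C10 acetoxy acid, via mixed anhydride 26 (not isolated)
Conditions: Ac2O, DMAP, Et3N, CH2Cl2, 25 °C; then aq. NaHCO3/THF; acidify to pH 4
Reagents that add atoms: acetic anhydride, CC(=O)OC(C)=O
Why: DMAP-catalysed acetylation (Steglich-type acylation) esterifies the tertiary C10 hydroxyl, and the mixed anhydride formed at C1 is hydrolysed on work-up.

Step 20
Reactants: 27 C10 acetoxy acid, 11 Meldrum's acid
Product: 28 acyl Meldrum's acid with C3 PMB ether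
Conditions: EDC·HCl, DMAP, CH2Cl2, 0 to 25 °C
Reagents that add atoms: none
Why: Carbodiimide activation and C-acylation of Meldrum's acid (Oikawa–Yonemitsu acylation) converts the C1 acid into the acyl Meldrum's acid that masks the acylketene.

Step 21
Reactants: 28 acyl Meldrum's acid with C3 PMB ether
Product: 29 acyl Meldrum's acid with free C3 hydroxyl
Conditions: DDQ, CH2Cl2/pH 7 buffer, 0 °C
Reagents that add atoms: none
Why: DDQ oxidizes only the electron-rich PMB ether to the oxocarbenium ion, which water cleaves (oxidative PMB removal), leaving benzyl and silyl ethers and the acetates.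

Step 22
Reactants: 29 acyl Meldrum's acid with free C3 hydroxyl
Product: 31 twelve-membered allyl β-keto lactone, via acylketene 30 (not isolated)
Conditions: toluene (1 mM), 110 °C
Reagents that add atoms: none
Why: Thermal cycloreversion of the acyl Meldrum's acid releases acetone and CO2 and gives the acylketene, which the C3 hydroxyl traps at high dilution (acylketene macrolactonization) to close the twelve-membered β-keto lactone.

Step 23
Reactants: 31 twelve-membered allyl β-keto lactone
Product: 32 ten-membered ketone with Z C4=C5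
Conditions: Pd(PPh3)4 (10 mol%), THF (2 mM), 25 to 45 °C
Reagents that add atoms: none
Why: Zerovalent palladium adds oxidatively to the allylic C3–O bond of 31 with ionization to a π-allylpalladium β-keto carboxylate ion pair; loss of CO2 leaves the palladium enolate of the C1 ketone, which can only be the C1=C2 enolate because C10 is fully substituted, and this carbon nucleophile recombines with the allyl unit at C3 to form C2–C3. The closest known reaction type is the Tsuji decarboxylative allylation (palladium-catalysed Carroll reaction) of allyl β-keto esters, here run intramolecularly so that the lactone is contracted by excision of CO2. The ten-membered ring closes by enolate attack on the terminal carbon of the tethered π-allyl unit within the ion pair that the twelve-membered lactone has preorganized, and no stereocentre is created. The step needs attack at C3 and not at C5, which is secured because C3 is a primary, unhindered terminus whereas C5 is flanked by the silyloxy-bearing C6 and would give an eight-membered ring. It also needs retention of the Z alkene, which follows because the anti-configured π-allyl formed from the Z ester is captured before the slower syn–anti isomerization through a σ-complex at the secondary carbon C5. The C6 triethylsilyl ether cannot ionize, so only the ester is activated, and the acetates and the benzyl ether are inert.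

Step 24
Reactants: 32 ten-membered ketone
Product: 33 C6 allylic alcohol
Conditions: HF·pyridine, pyridine, THF, 0 °C
Reagents that add atoms: none
Why: Buffered HF·pyridine cleaves the secondary triethylsilyl ether far faster than the hindered tert-butyldimethylsilyl ether (selective desilylation), releasing the C6 hydroxyl.

Step 25
Reactants: 33 C6 allylic alcohol
Product: 34 threo 4,5-epoxy C6 alcohol
Conditions: mCPBA, NaHCO3, CH2Cl2, 0 °C
Reagents that add atoms: 3-chloroperoxybenzoic acid, OOC(=O)c1cccc(Cl)c1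
Why: Hydroxyl-directed peracid epoxidation (Henbest epoxidation) of the Z allylic alcohol: allylic 1,3-strain places H6 in the alkene plane toward C3, the hydrogen-bonded peracid delivers oxygen syn to the C6 hydroxyl (threo), and this sets C4 and C5 as in the target.

Step 26
Reactants: 34 threo 4,5-epoxy C6 alcohol
Product: 35 4,5-epoxy C6 ketone
Conditions: Dess–Martin periodinane, NaHCO3, CH2Cl2, 0 to 25 °C
Reagents that add atoms: none
Why: Dess–Martin oxidation under bicarbonate buffer gives the α,β-epoxy ketone without epimerizing C7 or opening the epoxide.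

Step 27
Reactants: 35 4,5-epoxy C6 ketone
Product: 36 erythro 4,5-epoxy C6 alcohol
Conditions: Zn(BH4)2 (from ZnCl2 and NaBH4), Et2O, −40 to −20 °C
Reagents that add atoms: none
Why: Zn(BH4)2 chelates the ketone and epoxide oxygens and delivers hydride to the exposed face (chelation-controlled reduction of α,β-epoxy ketones), giving the erythro epoxy alcohol, that is C6 inverted to the target configuration, while the C1 ketone beside quaternary C10 reacts more slowly.

Step 28
Reactants: 36 erythro 4,5-epoxy C6 alcohol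
Product: 37 C6,C12 diol
Conditions: H2 (1 atm), Pd/C, EtOAc, 25 °C
Reagents that add atoms: none
Why: Hydrogenolysis of the benzyl ether over Pd/C (catalytic hydrogenolysis) frees the C12 alcohol at a stage where no alkene remains.

Step 29
Reactants: 37 C6,C12 diol
Product: 39 6,12-lactone C8 TBS ether, via lactol 38 (not isolated)
Conditions: TEMPO (cat.), PhI(OAc)2, CH2Cl2, 25 °C
Reagents that add atoms: none
Why: The TEMPO/PhI(OAc)2 oxidation takes the primary alcohol to the aldehyde, which closes to the lactol with the C6 hydroxyl and is oxidized on to the γ-lactone (oxidative lactonization), secondary alcohols being spared.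

Step 30
Reactants: 39 6,12-lactone C8 TBS ether
Product: 40 C8 alcohol
Conditions: HF·pyridine, pyridine, THF, 0 to 25 °C
Reagents that add atoms: none
Why: Fluoride cleaves the remaining silyl ether (desilylation) under buffered, non-basic conditions that do not eliminate the β-acetoxy lactone.

Step 31
Reactants: 40 C8 alcohol
Product: 41 CNP0166747.1
Conditions: methacrylic anhydride, DMAP (cat.), pyridine, CH2Cl2, 0 to 25 °C
Reagents that add atoms: methacrylic anhydride, C=C(C)C(=O)OC(=O)C(C)=C
Why: DMAP-catalysed acylation with the anhydride (Steglich-type esterification) installs the methacrylate at C8 under weakly basic conditions.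

Compound list
1 | (S)-2-methylglycidol | OC[C@@]1(C)CO1 | starting material
2 | (R)-2-methylpent-4-yne-1,2-diol | C#CC[C@@](C)(O)CO | intermediate
3 | (R)-2,2,4-trimethyl-4-(prop-2-yn-1-yl)-1,3-dioxolane | C#CC[C@@]1(C)OC(C)(C)OC1 | intermediate
4 | propargyl alcohol | C#CCO | starting material
5 | (Z)-3-iodo-2-methylprop-2-en-1-ol | OC/C(C)=C\I | intermediate
6 | (Z)-3-iodo-2-methylallyl 4-methoxybenzyl ether | COc1ccc(COC/C(C)=C\I)cc1 | intermediate
7 | (Z)-4-(4-methoxybenzyloxy)-3-methylbut-2-enal | COc1ccc(COC/C(C)=C\C=O)cc1 | intermediate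
8 | (6S)-enynol: C3 PMB ether, Z C4=C5, C6 hydroxyl, C7≡C8, C1/C10 acetonide | COc1ccc(COC/C(C)=C\[C@H](O)C#CC[C@@]2(C)OC(C)(C)OC2)cc1 | intermediate
9 | dienol: as 8 with E C7=C8 alkene | COc1ccc(COC/C(C)=C\[C@H](O)/C=C/C[C@@]2(C)OC(C)(C)OC2)cc1 | intermediate
10 | anti epoxy alcohol: trans C7–C8 epoxide anti to C6 hydroxyl | COc1ccc(COC/C(C)=C\[C@H](O)[C@@H]2O[C@H]2C[C@@]3(C)OC(C)(C)OC3)cc1 | intermediate
11 | Meldrum's acid | CC1(C)OC(=O)CC(=O)O1 | starting material
12 | C6 malonic half ester of 10 | COc1ccc(COC/C(C)=C\[C@H](OC(=O)CC(=O)O)[C@@H]2O[C@H]2C[C@@]3(C)OC(C)(C)OC3)cc1 | intermediate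
13 | all-trans γ-lactone (O6–C13) with C11 carboxylic acid and free C8 hydroxyl | COc1ccc(COC/C(C)=C\[C@@H]2OC(=O)[C@H](C(=O)O)[C@H]2[C@@H](O)C[C@@]3(C)OC(C)(C)OC3)cc1 | intermediate
14 | C8 TBS ether TBS ester of 13 | COc1ccc(COC/C(C)=C\[C@@H]2OC(=O)[C@H](C(=O)O[Si](C)(C)C(C)(C)C)[C@H]2[C@@H](O[Si](C)(C)C(C)(C)C)C[C@@]3(C)OC(C)(C)OC3)cc1 | intermediate
15 | lactone acid C8 TBS ether | COc1ccc(COC/C(C)=C\[C@@H]2OC(=O)[C@H](C(=O)O)[C@H]2[C@@H](O[Si](C)(C)C(C)(C)C)C[C@@]3(C)OC(C)(C)OC3)cc1 | intermediate
16 | isobutyl carbonic mixed anhydride of 15 | COc1ccc(COC/C(C)=C\[C@@H]2OC(=O)[C@H](C(=O)OC(=O)OCC(C)C)[C@H]2[C@@H](O[Si](C)(C)C(C)(C)C)C[C@@]3(C)OC(C)(C)OC3)cc1 | intermediate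
17 | lactone with C12 primary alcohol | COc1ccc(COC/C(C)=C\[C@@H]2OC(=O)[C@H](CO)[C@H]2[C@@H](O[Si](C)(C)C(C)(C)C)C[C@@]3(C)OC(C)(C)OC3)cc1 | intermediate
18 | lactone with C12 benzyl ether | COc1ccc(COC/C(C)=C\[C@@H]2OC(=O)[C@H](COCc4ccccc4)[C@H]2[C@@H](O[Si](C)(C)C(C)(C)C)C[C@@]3(C)OC(C)(C)OC3)cc1 | intermediate
19 | lactone with C1,C10 diol | COc1ccc(COC/C(C)=C\[C@@H]2OC(=O)[C@H](COCc4ccccc4)[C@H]2[C@@H](O[Si](C)(C)C(C)(C)C)C[C@@](C)(O)CO)cc1 | intermediate
20 | lactone with C10-hydroxy C1 aldehyde | COc1ccc(COC/C(C)=C\[C@@H]2OC(=O)[C@H](COCc4ccccc4)[C@H]2[C@@H](O[Si](C)(C)C(C)(C)C)C[C@@](C)(O)C=O)cc1 | intermediate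
21 | lactone with C10-hydroxy C1 carboxylic acid | COc1ccc(COC/C(C)=C\[C@@H]2OC(=O)[C@H](COCc4ccccc4)[C@H]2[C@@H](O[Si](C)(C)C(C)(C)C)C[C@@](C)(O)C(=O)O)cc1 | intermediate
22 | open-chain triol acid: C6, C13, C10 hydroxyls, C1 acid | COc1ccc(COC/C(C)=C\[C@H](O)[C@@H]([C@@H](COCc2ccccc2)CO)[C@@H](O[Si](C)(C)C(C)(C)C)C[C@@](C)(O)C(=O)O)cc1 | intermediate
23 | C13 monoacetate | COc1ccc(COC/C(C)=C\[C@H](O)[C@@H]([C@@H](COCc2ccccc2)COC(C)=O)[C@@H](O[Si](C)(C)C(C)(C)C)C[C@@](C)(O)C(=O)O)cc1 | intermediate
24 | C6 triethylsilyl ether triethylsilyl ester | COc1ccc(COC/C(C)=C\[C@H](O[Si](CC)(CC)CC)[C@@H]([C@@H](COCc2ccccc2)COC(C)=O)[C@@H](O[Si](C)(C)C(C)(C)C)C[C@@](C)(O)C(=O)O[Si](CC)(CC)CC)cc1 | intermediate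
25 | C6 triethylsilyl ether acid | COc1ccc(COC/C(C)=C\[C@H](O[Si](CC)(CC)CC)[C@@H]([C@@H](COCc2ccccc2)COC(C)=O)[C@@H](O[Si](C)(C)C(C)(C)C)C[C@@](C)(O)C(=O)O)cc1 | intermediate
26 | C10 acetate acetic mixed anhydride | COc1ccc(COC/C(C)=C\[C@H](O[Si](CC)(CC)CC)[C@@H]([C@@H](COCc2ccccc2)COC(C)=O)[C@@H](O[Si](C)(C)C(C)(C)C)C[C@@](C)(OC(C)=O)C(=O)OC(C)=O)cc1 | intermediate
27 | C10 acetoxy C1 acid | COc1ccc(COC/C(C)=C\[C@H](O[Si](CC)(CC)CC)[C@@H]([C@@H](COCc2ccccc2)COC(C)=O)[C@@H](O[Si](C)(C)C(C)(C)C)C[C@@](C)(OC(C)=O)C(=O)O)cc1 | intermediate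
28 | acyl Meldrum's acid (enol form) with C3 PMB ether | COc1ccc(COC/C(C)=C\[C@H](O[Si](CC)(CC)CC)[C@@H]([C@@H](COCc2ccccc2)COC(C)=O)[C@@H](O[Si](C)(C)C(C)(C)C)C[C@@](C)(OC(C)=O)C(O)=C2C(=O)OC(C)(C)OC2=O)cc1 | intermediate
29 | acyl Meldrum's acid with free C3 hydroxyl | OC/C(C)=C\[C@H](O[Si](CC)(CC)CC)[C@@H]([C@@H](COCc1ccccc1)COC(C)=O)[C@@H](O[Si](C)(C)C(C)(C)C)C[C@@](C)(OC(C)=O)C(O)=C1C(=O)OC(C)(C)OC1=O | intermediate
30 | acylketene | OC/C(C)=C\[C@H](O[Si](CC)(CC)CC)[C@@H]([C@@H](COCc1ccccc1)COC(C)=O)[C@@H](O[Si](C)(C)C(C)(C)C)C[C@@](C)(OC(C)=O)C(=O)C=C=O | intermediate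
31 | twelve-membered allyl β-keto lactone: C6 OTES, C8 OTBS, C12 OBn, C10 and C13 acetates | CC(C)(C)[Si](C)(C)O[C@H]1C[C@@](C)(OC(C)=O)C(=O)CC(=O)OC/C(C)=C\[C@H](O[Si](CC)(CC)CC)[C@H]1[C@@H](COCc1ccccc1)COC(C)=O | intermediate
32 | ten-membered ketone with Z C4=C5 | CC(C)(C)[Si](C)(C)O[C@H]1C[C@@](C)(OC(C)=O)C(=O)CC/C(C)=C\[C@H](O[Si](CC)(CC)CC)[C@H]1[C@@H](COCc1ccccc1)COC(C)=O | intermediate
33 | C6 allylic alcohol | CC(C)(C)[Si](C)(C)O[C@H]1C[C@@](C)(OC(C)=O)C(=O)CC/C(C)=C\[C@H](O)[C@H]1[C@@H](COCc1ccccc1)COC(C)=O | intermediate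
34 | threo 4,5-epoxy C6 alcohol | CC(C)(C)[Si](C)(C)O[C@H]1C[C@@](C)(OC(C)=O)C(=O)CC[C@@]2(C)O[C@H]2[C@H](O)[C@H]1[C@@H](COCc1ccccc1)COC(C)=O | intermediate
35 | 4,5-epoxy C6 ketone | CC(C)(C)[Si](C)(C)O[C@H]1C[C@@](C)(OC(C)=O)C(=O)CC[C@@]2(C)O[C@H]2C(=O)[C@H]1[C@@H](COCc1ccccc1)COC(C)=O | intermediate
36 | erythro 4,5-epoxy C6 alcohol (C6 as in the target) | CC(C)(C)[Si](C)(C)O[C@H]1C[C@@](C)(OC(C)=O)C(=O)CC[C@@]2(C)O[C@H]2[C@@H](O)[C@H]1[C@@H](COCc1ccccc1)COC(C)=O | intermediate
37 | C6,C12 diol | CC(C)(C)[Si](C)(C)O[C@H]1C[C@@](C)(OC(C)=O)C(=O)CC[C@@]2(C)O[C@H]2[C@@H](O)[C@H]1[C@@H](CO)COC(C)=O | intermediate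
38 | C12 lactol | CC(C)(C)[Si](C)(C)O[C@H]1C[C@@](C)(OC(C)=O)C(=O)CC[C@@]2(C)O[C@H]2[C@H]2OC(O)[C@@H](COC(C)=O)[C@H]21 | intermediate
39 | 6,12-lactone C8 TBS ether | CC(C)(C)[Si](C)(C)O[C@H]1C[C@@](C)(OC(C)=O)C(=O)CC[C@@]2(C)O[C@H]2[C@H]2OC(=O)[C@@H](COC(C)=O)[C@H]21 | intermediate
40 | 6,12-lactone C8 alcohol | O[C@H]1C[C@@](C)(OC(C)=O)C(=O)CC[C@@]2(C)O[C@H]2[C@H]2OC(=O)[C@@H](COC(C)=O)[C@H]21 | intermediate
41 | CNP0166747.1 | C=C(C)C(=O)O[C@H]1C[C@@](C)(OC(C)=O)C(=O)CC[C@@]2(C)O[C@H]2[C@H]2OC(=O)[C@@H](COC(C)=O)[C@H]21 | target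

Total step count: 31. Longest linear sequence: 29 steps (from 4 through steps 3–5 and 6–31).

Steps most likely to fail

Step 23. The allylpalladium enolate may be diverted before ring closure: protonation or β-hydride loss instead of C–C bond formation, attack at C5, syn–anti isomerization of the allyl unit, or intermolecular allylation. The fallback sets out from 28 and closes the ring with a stabilized nucleophile instead. Heating 28 with 2,2,2-trichloroethanol in toluene at 80 °C traps the acylketene as the trichloroethyl β-keto ester F1. DDQ then frees the C3 alcohol F2, and methyl chloroformate with pyridine gives the allylic methyl carbonate F3. Pd(PPh3)4 in THF at high dilution closes the ten-membered β-keto ester F4 by Tsuji–Trost alkylation of C2 at C3. Zn dust in aqueous KH2PO4/THF cleaves the trichloroethyl ester, and the β-keto acid loses CO2 on gentle warming. The fallback comes back to the route at 32.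

Step 27. Hydride may also attack the C1 ketone, and the ring conformation may override chelation control so that the wrong C6 epimer forms. The fallback sets out from 34 and inverts C6 by substitution instead of by oxidation and reduction. Mitsunobu reaction with chloroacetic acid, PPh3 and diisopropyl azodicarboxylate in THF gives the C6-inverted chloroacetate F5. Thiourea with NaHCO3 in ethanol removes the chloroacetyl group without touching the acetates. The fallback comes back to the route at 36.

Step 25. The ten-membered ring may impose a rotamer about C5–C6 other than the allylic-strain minimum, so that the hydroxyl delivers oxygen to the opposite alkene face.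

Further compounds
F1 | step 23 | 2,2,2-trichloroethyl β-keto ester with C3 PMB ether | COc1ccc(COC/C(C)=C\[C@H](O[Si](CC)(CC)CC)[C@@H]([C@@H](COCc2ccccc2)COC(C)=O)[C@@H](O[Si](C)(C)C(C)(C)C)C[C@@](C)(OC(C)=O)C(=O)CC(=O)OCC(Cl)(Cl)Cl)cc1
F2 | step 23 | 2,2,2-trichloroethyl β-keto ester with free C3 hydroxyl | OC/C(C)=C\[C@H](O[Si](CC)(CC)CC)[C@@H]([C@@H](COCc1ccccc1)COC(C)=O)[C@@H](O[Si](C)(C)C(C)(C)C)C[C@@](C)(OC(C)=O)C(=O)CC(=O)OCC(Cl)(Cl)Cl
F3 | step 23 | C3 allylic methyl carbonate of the trichloroethyl β-keto ester | COC(=O)OC/C(C)=C\[C@H](O[Si](CC)(CC)CC)[C@@H]([C@@H](COCc1ccccc1)COC(C)=O)[C@@H](O[Si](C)(C)C(C)(C)C)C[C@@](C)(OC(C)=O)C(=O)CC(=O)OCC(Cl)(Cl)Cl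
F4 | step 23 | ten-membered ketone with C2 trichloroethyl ester | CC(C)(C)[Si](C)(C)O[C@H]1C[C@@](C)(OC(C)=O)C(=O)C(C(=O)OCC(Cl)(Cl)Cl)C/C(C)=C\[C@H](O[Si](CC)(CC)CC)[C@H]1[C@@H](COCc1ccccc1)COC(C)=O
F5 | step 27 | C6-inverted chloroacetate of the 4,5-epoxide | CC(C)(C)[Si](C)(C)O[C@H]1C[C@@](C)(OC(C)=O)C(=O)CC[C@@]2(C)O[C@H]2[C@@H](OC(=O)CCl)[C@H]1[C@@H](COCc1ccccc1)COC(C)=O
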